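**Plan**

- Retrosynthetic cuts: first the O3–Si bond of a 3-O-silyl glycerol, then both C5–C6 bonds of the two 4,6-diyne units in one operation. This leaves a glycerol bis(5-bromopent-4-ynoate) (two ester C–O bonds, built on (S)-solketal) and two copies of a C6–C18 epoxy alkyne.
- The epoxy alkyne is cut at C6≡C7 (back to a formyl group at C7), at both C–O bonds of the C8–O–C9 oxirane (back to a C8=C9 enal), at C8=C9 (Wittig) and at C14–C15 (alkyne–alkyne coupling of hex-5-yn-1-ol with but-1-yne).
- Enabling feature: each oxirane oxygen bridges C8 and C9 directly beside C7, which can be carried as an aldehyde. The only other C=C bonds, the Z,Z-diene C13=C14–C15=C16, sit three methylenes away and are electron-rich. As an iminium ion, C8=C9 is therefore the sole acceptor for H2O2, and the oxirane (the only ring made) can be closed with the diene already in place.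
- Forward order: C10 diyne → Z,Z-dienal → C12 trienal → oxirane → terminal alkyne. Separately: solketal → silyl diol → bis(pentynoate) → bis(bromoalkyne). Both chains are then attached at once and the silyl group is removed last.
- Stereochemistry: C8 and C9 of both chains come from the catalyst-controlled epoxidation (trans through the stepwise ring closure), 13Z,15Z from the zinc cis-reduction, and glycerol C2 from (S)-solketal.

Key step: step 6

Assumption: acyl-chain atoms are numbered C1 (carboxyl carbon) to C18; each chain is then an (8S,9S,13Z,15Z)-8,9-epoxyoctadeca-13,15-dien-4,6-diynoyl group, and the target is the 1,2-diacyl-sn-glycerol.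

Assumption: the catalyst enantiomer in step 6 is chosen from the steric model of the E,s-trans iminium ion (attack anti to the diarylmethyl silyl ether arm), which assigns the (2R,3S)-aldehyde to the (R)-catalyst. The configuration of 9 is to be correlated with the tartrate-derived sample of the first fallback, and the mirror-image catalyst would be used if the correlation demands it.

**Route**

Step 1
Reactants: 1 hex-5-yn-1-ol
Product: 2 6-bromohex-5-yn-1-ol
Conditions: NBS (1.1 equiv), AgNO3 (10 mol %), acetone, rt, dark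
Reagents that add atoms: N-bromosuccinimide, O=C1CCC(=O)N1Br
Why: Silver-catalysed electrophilic bromination of the terminal alkyne C–H (through the silver acetylide) is the standard route to 1-bromoalkynes and leaves the primary alcohol untouched.

Step 2
Reactants: 2 6-bromohex-5-yn-1-ol; 3 but-1-yne
Product: 4 deca-5,7-diyn-1-ol
Conditions: CuCl (10 mol %), NH2OH·HCl (30 mol %), 30% aq n-BuNH2, but-1-yne (3 equiv, condensed), 0 °C, slow addition of 2
Reagents that add atoms: none
Why: Cadiot–Chodkiewicz coupling, in which the copper acetylide of but-1-yne (copper kept monovalent by hydroxylamine) displaces bromide from 2; the cheap volatile alkyne is used in excess to suppress homocoupling of 2.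

Step 3
Reactants: 4 deca-5,7-diyn-1-ol
Product: 5 (5Z,7Z)-deca-5,7-dien-1-ol
Conditions: Zn dust activated with Cu(OAc)2 and AgNO3, MeOH/H2O (1:1), 40 °C
Reagents that add atoms: none
Why: The Zn(Cu/Ag) couple in a protic medium adds hydrogen cis across each triple bond of a conjugated diyne and stops at the alkene stage, so both new double bonds should be Z without the over-reduction of catalytic hydrogenation.

Step 4
Reactants: 5 (5Z,7Z)-deca-5,7-dien-1-ol
Product: 6 (5Z,7Z)-deca-5,7-dienal
Conditions: Dess–Martin periodinane, NaHCO3, CH2Cl2, 0 °C → rt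
Reagents that add atoms: none
Why: Buffered Dess–Martin oxidation converts the primary alcohol into the aldehyde at neutral pH and should leave the isomerisation-prone Z,Z-diene unchanged.

Step 5
Reactants: 6 (5Z,7Z)-deca-5,7-dienal; 7 (triphenylphosphoranylidene)acetaldehyde
Product: 8 (2E,7Z,9Z)-dodeca-2,7,9-trienal
Conditions: 7 (1.1 equiv), toluene, 80 °C
Reagents that add atoms: none
Why: Wittig reaction with the stabilised formylmethylene ylide is E-selective, and the product enal is a poorer electrophile than the saturated aldehyde, so a single two-carbon homologation is expected with near-stoichiometric ylide.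

Step 6
Reactants: 8 (2E,7Z,9Z)-dodeca-2,7,9-trienal
Product: 9 (2R,3S)-3-[(4Z,6Z)-nona-4,6-dien-1-yl]oxirane-2-carbaldehyde
Conditions: (R)-2-{bis[3,5-bis(trifluoromethyl)phenyl][(trimethylsilyl)oxy]methyl}pyrrolidine (10 mol %), 35% aq H2O2 (1.3 equiv), CH2Cl2, rt
Reagents that add atoms: hydrogen peroxide, OO
Why: The secondary amine condenses with 8 to the E,s-trans iminium ion, H2O2 adds to its β-carbon (C3, chain C9), and the β-hydroperoxy enamine then attacks the proximal peroxide oxygen through C2, expelling hydroxide before hydrolysis releases 9 and the catalyst. The closest known reaction type is the diarylprolinol silyl ether-catalysed, Weitz–Scheffer-type epoxidation of 2-enals with aqueous H2O2, of which this is a direct application. The oxirane, the only ring formed, closes in a 3-exo-tet mode at oxygen. C3 is set by peroxide attack on the face of the iminium ion not covered by the C(Ar)2OSiMe3 arm, and C2 by enamine attack from that same open face; with free rotation about C2–C3 in the intermediate this gives the trans-oxirane, (2R,3S) with the (R)-catalyst on the shielding model. The step needs chemoselectivity for C2=C3 over the C7=C8/C9=C10 diene: only the iminium-bound alkene accepts the nucleophilic oxidant, the isolated electron-rich Z,Z-diene has no pathway to react with H2O2 without a peracid or metal, and the near-neutral medium should not isomerise it. Any Z-enal carried over from step 5 should also give a trans product through the rotatable enamine intermediate.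

Step 7
Reactants: 9 (2R,3S)-3-[(4Z,6Z)-nona-4,6-dien-1-yl]oxirane-2-carbaldehyde
Product: 10 (2S,3S)-2-ethynyl-3-[(4Z,6Z)-nona-4,6-dien-1-yl]oxirane
Conditions: dimethyl (1-diazo-2-oxopropyl)phosphonate, K2CO3, MeOH, 0 °C → rt
Reagents that add atoms: dimethyl (1-diazo-2-oxopropyl)phosphonate, CC(=O)C(=[N+]=[N-])P(=O)(OC)OC
Why: Ohira–Bestmann form of the Seyferth–Gilbert homologation, in which the diazomethylphosphonate anion released by methanolysis adds to the aldehyde and loss of phosphate and N2 with a 1,2-hydrogen shift gives the terminal alkyne; the oxirane C–H is too weakly acidic to epimerise with K2CO3, so both centres are kept (the descriptor at the alkyne-bearing carbon becomes S by priority rules only).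

Step 8
Reactants: 11 (S)-solketal (1,2-O-isopropylidene-sn-glycerol)
Product: 12 3-O-(tert-butyldiphenylsilyl)-1,2-O-isopropylidene-sn-glycerol
Conditions: TBDPSCl, imidazole, CH2Cl2, rt
Reagents that add atoms: tert-butyl(chloro)diphenylsilane, CC(C)(C)[Si](Cl)(c1ccccc1)c1ccccc1
Why: Silylation of the only free hydroxyl of the chiral-pool acetonide is routine, and the tert-butyldiphenylsilyl group is chosen because it withstands the acid of the next step.

Step 9
Reactants: 12 3-O-(tert-butyldiphenylsilyl)-1,2-O-isopropylidene-sn-glycerol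
Product: 13 3-O-(tert-butyldiphenylsilyl)-sn-glycerol
Conditions: AcOH/H2O (4:1), 40 °C
Reagents that add atoms: none
Why: Acid-catalysed hydrolysis of the terminal isopropylidene acetal frees the sn-1 and sn-2 hydroxyls, while the primary tert-butyldiphenylsilyl ether is stable to aqueous acetic acid and the stereocentre is not involved.

Step 10
Reactants: 13 3-O-(tert-butyldiphenylsilyl)-sn-glycerol; 14 pent-4-ynoic acid
Product: 15 3-O-(tert-butyldiphenylsilyl)-1,2-di-O-(pent-4-ynoyl)-sn-glycerol
Conditions: 14 (2.4 equiv), N-(3-dimethylaminopropyl)-N′-ethylcarbodiimide hydrochloride, DMAP (cat.), CH2Cl2, 0 °C → rt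
Reagents that add atoms: none
Why: Steglich-type esterification acylates both the primary and the secondary hydroxyl with the simple, robust acid used in excess, without touching the silyl ether or the stereocentre.

Step 11
Reactants: 15 3-O-(tert-butyldiphenylsilyl)-1,2-di-O-(pent-4-ynoyl)-sn-glycerol
Product: 16 1,2-bis-O-(5-bromopent-4-ynoyl)-3-O-(tert-butyldiphenylsilyl)-sn-glycerol
Conditions: NBS (2.3 equiv), AgNO3 (20 mol %), acetone, rt, dark
Reagents that add atoms: N-bromosuccinimide, O=C1CCC(=O)N1Br
Why: The same silver-catalysed alkyne C–H bromination as in step 1, applied to both termini; esters and the silyl ether are inert to it.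

Step 12
Reactants: 16 1,2-bis-O-(5-bromopent-4-ynoyl)-3-O-(tert-butyldiphenylsilyl)-sn-glycerol; 10 (2S,3S)-2-ethynyl-3-[(4Z,6Z)-nona-4,6-dien-1-yl]oxirane (two equivalents enter the product)
Product: 17 3-O-(tert-butyldiphenylsilyl)-1,2-bis-O-{7-[(2S,3S)-3-[(4Z,6Z)-nona-4,6-dien-1-yl]oxiran-2-yl]hepta-4,6-diynoyl}-sn-glycerol
Conditions: 10 (2.4 equiv), CuCl (20 mol %), NH2OH·HCl, 30% aq n-BuNH2, CH2Cl2, 0 °C, slow addition of 16, dark
Reagents that add atoms: none
Why: Twofold Cadiot–Chodkiewicz coupling, in which the copper acetylide of 10 displaces bromide from each of the two equivalent, mutually remote bromoalkyne termini to form both C5–C6 bonds; brief, cold conditions of this type are tolerated by esters and propargylic oxiranes, and no stereocentre is involved.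

Step 13
Reactants: 17 3-O-(tert-butyldiphenylsilyl)-1,2-bis-O-{7-[(2S,3S)-3-[(4Z,6Z)-nona-4,6-dien-1-yl]oxiran-2-yl]hepta-4,6-diynoyl}-sn-glycerol
Product: 18 1,2-bis-O-{7-[(2S,3S)-3-[(4Z,6Z)-nona-4,6-dien-1-yl]oxiran-2-yl]hepta-4,6-diynoyl}-sn-glycerol (CNP0301966.1)
Conditions: TBAF, AcOH (1.2 equiv per fluoride), THF, 0 °C → rt
Reagents that add atoms: none
Why: Fluoride cleaves the Si–O bond while acetic acid keeps the liberated primary hydroxyl protonated, so the sn-2 acyl group should not migrate to O3; esters, oxiranes, diynes and dienes are inert to buffered fluoride, and this is the usual release of 1,2-diacyl-sn-glycerols from 3-O-silyl ethers.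

**Compound list**

1 | hex-5-yn-1-ol | C#CCCCCO | starting material
2 | 6-bromohex-5-yn-1-ol | OCCCCC#CBr | intermediate
3 | but-1-yne | CCC#C | starting material
4 | deca-5,7-diyn-1-ol | CCC#CC#CCCCCO | intermediate
5 | (5Z,7Z)-deca-5,7-dien-1-ol | CC/C=C\C=C/CCCCO | intermediate
6 | (5Z,7Z)-deca-5,7-dienal | CC/C=C\C=C/CCCC=O | intermediate
7 | (triphenylphosphoranylidene)acetaldehyde | O=CC=P(c1ccccc1)(c1ccccc1)c1ccccc1 | starting material
8 | (2E,7Z,9Z)-dodeca-2,7,9-trienal | O=C/C=C/CCC/C=C\C=C/CC | intermediate
9 | (2R,3S)-3-[(4Z,6Z)-nona-4,6-dien-1-yl]oxirane-2-carbaldehyde | O=C[C@@H]1O[C@H]1CCC/C=C\C=C/CC | intermediate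
10 | (2S,3S)-2-ethynyl-3-[(4Z,6Z)-nona-4,6-dien-1-yl]oxirane | C#C[C@@H]1O[C@H]1CCC/C=C\C=C/CC | intermediate
11 | (S)-solketal, [(4S)-2,2-dimethyl-1,3-dioxolan-4-yl]methanol (1,2-O-isopropylidene-sn-glycerol) | CC1(C)OC[C@H](CO)O1 | starting material
12 | 3-O-(tert-butyldiphenylsilyl)-1,2-O-isopropylidene-sn-glycerol, tert-butyl{[(4R)-2,2-dimethyl-1,3-dioxolan-4-yl]methoxy}diphenylsilane | CC1(C)OC[C@H](CO[Si](c2ccccc2)(c2ccccc2)C(C)(C)C)O1 | intermediate
13 | 3-O-(tert-butyldiphenylsilyl)-sn-glycerol, (2R)-3-[(tert-butyldiphenylsilyl)oxy]propane-1,2-diol | OC[C@H](CO[Si](c1ccccc1)(c1ccccc1)C(C)(C)C)O | intermediate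
14 | pent-4-ynoic acid | C#CCCC(=O)O | starting material
15 | 3-O-(tert-butyldiphenylsilyl)-1,2-di-O-(pent-4-ynoyl)-sn-glycerol | C#CCCC(=O)OC[C@H](CO[Si](c1ccccc1)(c1ccccc1)C(C)(C)C)OC(=O)CCC#C | intermediate
16 | 1,2-bis-O-(5-bromopent-4-ynoyl)-3-O-(tert-butyldiphenylsilyl)-sn-glycerol | BrC#CCCC(=O)OC[C@H](CO[Si](c1ccccc1)(c1ccccc1)C(C)(C)C)OC(=O)CCC#CBr | intermediate
17 | 3-O-(tert-butyldiphenylsilyl)-1,2-bis-O-{7-[(2S,3S)-3-[(4Z,6Z)-nona-4,6-dien-1-yl]oxiran-2-yl]hepta-4,6-diynoyl}-sn-glycerol | CC/C=C\C=C/CCC[C@@H]1O[C@H]1C#CC#CCCC(=O)OC[C@H](CO[Si](c1ccccc1)(c1ccccc1)C(C)(C)C)OC(=O)CCC#CC#C[C@@H]1O[C@H]1CCC/C=C\C=C/CC | intermediate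
18 | 1,2-bis-O-{7-[(2S,3S)-3-[(4Z,6Z)-nona-4,6-dien-1-yl]oxiran-2-yl]hepta-4,6-diynoyl}-sn-glycerol, the (2S)-3-hydroxypropane-1,2-diyl diester (CNP0301966.1) | CC/C=C\C=C/CCC[C@@H]1O[C@H]1C#CC#CCCC(=O)OC[C@H](CO)OC(=O)CCC#CC#C[C@@H]1O[C@H]1CCC/C=C\C=C/CC | target

**Step count**

Total: 13 steps. Longest linear sequence: 9 steps (steps 1–7, 12, 13).

**Steps most likely to fail**

Step 6. The facial selectivity may be insufficient or its sense opposite to the model, conversion of the lipophilic enal in the two-phase medium may stall, and the epoxy aldehyde may be lost through hydrate or peroxyhydrate formation on work-up. The fallback sets out from trienal 8. Luche 1,2-reduction (NaBH4, CeCl3·7H2O, MeOH, 0 °C) should give (2E,7Z,9Z)-dodeca-2,7,9-trien-1-ol F1. Hydroxyl-directed Katsuki–Sharpless epoxidation (Ti(OiPr)4, L-(+)-diethyl tartrate, t-BuOOH, 4 Å sieves, CH2Cl2, −20 °C) should then give [(2S,3S)-3-[(4Z,6Z)-nona-4,6-dien-1-yl]oxiran-2-yl]methanol F2; only the titanium-bound allylic alkene is epoxidised and the absolute sense is fixed by the tartrate. Buffered Dess–Martin oxidation brings the route back at aldehyde 9. The same sample serves as the configurational reference for the organocatalytic product.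

Step 12. The second coupling may lag behind the first and leave mono-coupled bromoalkyne, the alkyne 10 may homocouple, and prolonged contact with the primary amine may open the oxiranes or cleave the glyceryl esters. The fallback sets out from acid 14 and alkyne 10 and joins chain and glycerol by esterification instead. Fischer esterification of 14 (MeOH, cat. H2SO4) gives methyl pent-4-ynoate F3, and bromination (NBS, AgNO3, acetone) gives methyl 5-bromopent-4-ynoate F4. A single Cadiot–Chodkiewicz coupling with 10 gives methyl 7-[(2S,3S)-3-[(4Z,6Z)-nona-4,6-dien-1-yl]oxiran-2-yl]hepta-4,6-diynoate F5. Saponification (LiOH, THF/H2O, 0 °C) gives 7-[(2S,3S)-3-[(4Z,6Z)-nona-4,6-dien-1-yl]oxiran-2-yl]hepta-4,6-diynoic acid F6. Carbodiimide/DMAP esterification of diol 13 with F6 (2.3 equiv) brings the route back at compound 17.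

Step 13. Cleavage of the hindered silyl ether may be slow enough to invite migration of the sn-2 acyl group to O3 through the liberated hydroxyl, and fluoride or acid may open the propargylic oxiranes; migration may also occur on silica, so boric acid-doped silica would be used. The fallback replaces fluoride cleavage by neutral oxidative cleavage and sets out from (S)-solketal 11. Alkylation (NaH, 4-methoxybenzyl chloride, DMF) gives 3-O-(4-methoxybenzyl)-1,2-O-isopropylidene-sn-glycerol F7, and aqueous acetic acid gives 3-O-(4-methoxybenzyl)-sn-glycerol F8. Esterification with 14 as in step 10 gives 3-O-(4-methoxybenzyl)-1,2-di-O-(pent-4-ynoyl)-sn-glycerol F9, and bromination as in step 11 gives 1,2-bis-O-(5-bromopent-4-ynoyl)-3-O-(4-methoxybenzyl)-sn-glycerol F10. Twofold coupling with 10 as in step 12 gives 3-O-(4-methoxybenzyl)-1,2-bis-O-{7-[(2S,3S)-3-[(4Z,6Z)-nona-4,6-dien-1-yl]oxiran-2-yl]hepta-4,6-diynoyl}-sn-glycerol F11. DDQ in CH2Cl2/pH 7 buffer at 0 °C removes the benzyl ether without generating an alkoxide and comes back to the route at target 18.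

**Further compounds**

F1 | step 6 | (2E,7Z,9Z)-dodeca-2,7,9-trien-1-ol | OC/C=C/CCC/C=C\C=C/CC
F2 | step 6 | [(2S,3S)-3-[(4Z,6Z)-nona-4,6-dien-1-yl]oxiran-2-yl]methanol | OC[C@@H]1O[C@H]1CCC/C=C\C=C/CC
F3 | step 12 | methyl pent-4-ynoate | C#CCCC(=O)OC
F4 | step 12 | methyl 5-bromopent-4-ynoate | BrC#CCCC(=O)OC
F5 | step 12 | methyl 7-[(2S,3S)-3-[(4Z,6Z)-nona-4,6-dien-1-yl]oxiran-2-yl]hepta-4,6-diynoate | COC(=O)CCC#CC#C[C@@H]1O[C@H]1CCC/C=C\C=C/CC
F6 | step 12 | 7-[(2S,3S)-3-[(4Z,6Z)-nona-4,6-dien-1-yl]oxiran-2-yl]hepta-4,6-diynoic acid | OC(=O)CCC#CC#C[C@@H]1O[C@H]1CCC/C=C\C=C/CC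
F7 | step 13 | 3-O-(4-methoxybenzyl)-1,2-O-isopropylidene-sn-glycerol | CC1(C)OC[C@H](COCc2ccc(OC)cc2)O1
F8 | step 13 | 3-O-(4-methoxybenzyl)-sn-glycerol | OC[C@H](COCc1ccc(OC)cc1)O
F9 | step 13 | 3-O-(4-methoxybenzyl)-1,2-di-O-(pent-4-ynoyl)-sn-glycerol | C#CCCC(=O)OC[C@H](COCc1ccc(OC)cc1)OC(=O)CCC#C
F10 | step 13 | 1,2-bis-O-(5-bromopent-4-ynoyl)-3-O-(4-methoxybenzyl)-sn-glycerol | BrC#CCCC(=O)OC[C@H](COCc1ccc(OC)cc1)OC(=O)CCC#CBr
F11 | step 13 | 3-O-(4-methoxybenzyl)-1,2-bis-O-{7-[(2S,3S)-3-[(4Z,6Z)-nona-4,6-dien-1-yl]oxiran-2-yl]hepta-4,6-diynoyl}-sn-glycerol | CC/C=C\C=C/CCC[C@@H]1O[C@H]1C#CC#CCCC(=O)OC[C@H](COCc1ccc(OC)cc1)OC(=O)CCC#CC#C[C@@H]1O[C@H]1CCC/C=C\C=C/CC
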